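# Proposed synthesis of CNP0206695.1, methyl 15-acetoxylabda-8,13E-dien-19-oate

## The problem

- The target is a trans-fused decalin (ring A: C1–C5 and C10; ring B: C5–C10) with a tetrasubstituted C8=C9 alkene in ring B. C9 carries a five-carbon chain that ends in an (E)-trisubstituted allylic acetate.
- Its three stereocentres are contiguous on ring A. C4 is quaternary, with an axial β ester (C19) and an equatorial α methyl group. C5 bears an α hydrogen. C10 is quaternary with a β methyl group (C20), so the ester and the angular methyl group are 1,3-diaxial.
- Stereocontrol can only run outward from C10. Once the angular methyl group is in place it directs axial (α) protonation at C5 and equatorial (α) attack of a carbon electrophile at C4. Neither C4 nor C5 can be used to build C10, and the chain has no stereocentre, so the absolute configuration must be brought to C10 from outside.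
- Two quaternary carbons flank one methine, and the tetrasubstituted alkene must lie between C8 and C9, not at C7 or exocyclic.
- The allylic acetate will not survive zerovalent palladium, dissolving metals, hydride or strong base. The two alkenes together invite acid-promoted migration or cyclisation. The axial ester is hindered and robust. The chain therefore comes late and the acetate last.
- The enabling feature is that C20 sits on a ring-fusion carbon whose neighbour C5 carries only hydrogen. C20 can be introduced as the CH2 of a cyclopropane across a C5=C10 alkene, delivered by a hydroxyl on C4. The C5–C20 bond can later be cut reductively through a C4 carbonyl, which leaves an enolate exactly where the C4 substituents have to go.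

## Retrosynthesis

**27 to 26 to 25 (O–acetyl bond).** The acetate is cut first. An allylic acetate would ionise under the palladium catalysis that attaches the chain, so C15 is carried as a silyl ether in 25 and freed in 26 only at the end. The precursor is barely simpler, but this removes the one group that would constrain every earlier step. The forward steps are routine.

**25 to 20 and 23 (C9–C11 bond).** Cutting here separates the decalin from the whole chain in one stroke. The enol triflate 20 fixes the alkene between C8 and C9, which dehydration of a C9 carbinol would not. A cut at C11–C12 or C12–C13 would leave a homoallylic or allylic decalin fragment that needs more steps to make. Diene 23 is hydroborated to borane 24, which carries the (E)-alkene unchanged. The forward reaction must join a primary alkylborane to a hindered, tetrasubstituted alkenyl triflate.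

**20 to 18 to 16 to 15 to 14 (C8–C17 bond, C9 oxidation level).** The C8 methyl group and the triflate both come from the C9 ketone 16. Because C10 is quaternary, 16 can enolise only toward C8, so methylation (18) and triflation (20) need no regiocontrol. Ketone 16 comes from carbinol 15 and its silyl ether 14. The C9 oxygen is thus a spectator that is carried through the ring A chemistry and used only here.

**14 to 12 to 11 (C4–CH3, C5–H, then C4–C19).** The methyl group on C4 and the hydrogen on C5 are removed together, which leads to the unsaturated ester 12. In the forward sense its reduction gives the trans ring fusion and an ester enolate that is methylated from the α face, leaving the ester axial. The neighbouring option, adding the carboxyl carbon to a C4-methyl enolate, would give the C4 epimer. Ester 12 comes from enol triflate 11 by carbonylation. Two quaternary-centre problems are reduced to one alkene.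

**11 to 9 via 10 (C5–C20 bond, drawn in reverse).** Triflate 11 is the trapped form of enolate 10. Joining C20 to C5 in 10 gives the cyclopropyl ketone 9. Forward, electron transfer must cleave C5–C20 and not the ring-fusion bond C5–C10. The enolate must be caught on oxygen before it can equilibrate toward C3. This cut removes the angular methyl group as a separate problem and explains why C4 is at the ketone level.

**9 to 8 to 7 (C20–C10 and C20–C5, the key cut).** Removing the CH2 from propellanol 8 gives the allylic alcohol 7, a ring-fusion alkene with a hydroxyl on C4 (β) and a silyl ether on C9 (α). This is preferred to conjugate addition of a methyl nucleophile to a C5=C10 enone, which would leave the C10 face to a weak bias from C9. Here a covalently bound reagent sets C10. The precursor has no quaternary carbon and only two carbinol stereocentres.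

**7 to 6 to 5 to 2 to 1.** The C4 carbinol of 7 comes from enone 6 by a reagent-controlled reduction. Enone 6 is the silyl ether of hydroxy enone 5. Enone 5 is the dearomatised form of tetralol 2 (through 3 and 4). Tetralol 2 comes from the commercial tetralone 1 by enantioselective reduction. Both carbinol centres are set by catalysts, so their trans relationship is a matter of choosing catalyst enantiomers. The demanding step is the arene reduction, which has to leave a benzylic C–O bond intact.

**23 to 22 to 21.** The diene is the semihydrogenation product of the silylated enynol 22. Enynol 21 is commercial as the (E)-isomer, so the alkene geometry is bought, not made.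

## Roads not taken

**Alternative 1:** intramolecular Diels–Alder reaction of an alkylidene malonate.
- Cut: C3–C4 and C5–C10. This opens ring A to the tethered triene A2 (diene C10=C1–C2=C3, alkylidene malonate C4=C5, tether C6–C9 with C9 as a dioxolane).
- Forward key step: a chiral bis(oxazoline) complex of divalent copper, for example from Cu(SbF6)2, would chelate the malonate and promote cycloaddition to A1. Ring A closes as the cycloaddition ring and ring B through the tether.
- Merits: both rings, C5, C10 and the C4 quaternary carbon arise in one catalytic step, and the route would converge with the present one at ketone 16.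
- Weak points:
  - The diene terminus C10 carries two carbon substituents, so its methyl group is forced to the inside of the s-cis diene, and a quaternary centre must form at that crowded terminus.
  - Enantioselective cycloadditions of alkylidene malonates that create a quaternary carbon on the diene side are not established.
  - The trans ring fusion depends on an endo/exo preference set by the tether, not by the catalyst.
  - Afterwards the twin esters must be told apart (the equatorial one reduced to methyl, about four steps) and the C1=C2 alkene hydrogenated.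
- Comparison: if the cycloaddition worked, 16 would be reached in fewer than the eleven steps needed here and with more convergence, which is a real advantage. The chosen plan sets against it a stereochemical course that rests at each centre on an established directing effect, and a C4 that is made with its two different substituents.

**Alternative 2:** Diels–Alder reaction of a dimethylbenzoquinone.
- Cut: C1–C10 and C4–C5. Ring A is removed as the diene A5, and ring B is the quinone A4.
- Forward key step: a chiral oxazaborolidinium Lewis acid activates A4, and A5 adds across the methyl-bearing C5=C10 double bond to give the cis-fused adduct A3.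
- Merits: one catalytic step gives the bicycle with the C10 quaternary centre, the C8 methyl group and the C9 carbonyl already present. Such quinone cycloadditions have closer precedent than the arene reduction used here.
- Weak points:
  - A3 is cis-fused, so C5 must be epimerised through the C6 ketone, and with an angular methyl group the trans isomer is not clearly favoured.
  - C6 carries an oxygen the target lacks, the C7=C8 alkene lies on the wrong side of C8, and C2=C3 must be reduced.
  - C4 is only tertiary, so the quaternary centre needs oxidation to the aldehyde, methylation and oxidation again, with a facial outcome that depends on the trans fusion being in place first.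
  - Two similar ketones (C6, C9) must be distinguished when the chain is attached.
- Comparison: this road is better in the speed with which ring B is functionalised and saves the late C8 methylation. The chosen plan sets against it that it carries no surplus oxygen, never inverts a ring fusion, and makes C4 and C5 in one operation.

**Alternative 3:** three-component conjugate addition and enolate trapping.
- Cut: C9–C10 and C5–C6, with ring B left open. Ring A is 3-methylcyclohex-2-enone A7, the chain arrives as the alkenylaluminium A8, and C6–C8 with C17 come from but-3-en-2-one A9.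
- Forward key step: copper-catalysed enantioselective addition of A8 to C10 of A7 (a copper salt such as CuCl2 with a chiral N-heterocyclic carbene), then Michael addition of the enolate to A9, giving A6. No ring closes.
- Merits: it is the most convergent of the four. The whole chain and the absolute configuration at C10 are in place after the first step, and this kind of quaternary-centre formation is well precedented.
- Weak points:
  - An aluminium enolate is a poor Michael donor toward a polymerisable enone and exchanges protons easily, so the one-pot trapping would probably have to be split.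
  - Ring B must then be closed by making the tetrasubstituted C8=C9 alkene from a 1,1-disubstituted alkene and a methyl ketone, the most difficult kind of ring-closing olefination.
  - The C4 quaternary centre must be built next to an epimerisable C5 while the allylic silyl ether is on board, which excludes the dissolving-metal steps that make C4 and C5 simple here.
- Comparison: this road could be markedly shorter and is superior in convergence. The chosen plan sets against it the late arrival of the fragile chain, an alkene position fixed by an enol triflate, and a C4/C5 construction of known stereochemical course.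

Key step: step 5

## Remarks on the chemistry

- Positions are given in labdane numbering (C4 ester-bearing carbon, C10 angular-methyl carbon, C20 that methyl group). α is the face of the C5 hydrogen, β that of the C10 methyl group.
- Ketone 18 is carried on as a mixture of C8 epimers, since C8 becomes sp2 in step 13. Its SMILES leaves that centre open, as does that of the transient diene 4 at its ring-fusion carbon.
- Enynol 21 is assumed to be purchased as the pure (E)-isomer.

## Route

Step 1
Reactants: 1 5-methoxy-3,4-dihydronaphthalen-1(2H)-one
Product: 2 (R)-5-methoxy-1,2,3,4-tetrahydronaphthalen-1-ol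
Conditions: RuCl[(R,R)-TsDPEN](p-cymene) (0.5 mol%), HCO2H/Et3N (5:2), 30 °C
Reagents that add atoms: none
Why: Noyori asymmetric transfer hydrogenation of an aryl alkyl ketone, for which 1-tetralones are among the best substrates. The (R,R)-ligand directs hydride to the face that gives the (R)-carbinol at C9, the first stereocentre of the route.

Step 2
Reactants: 2 (R)-5-methoxy-1,2,3,4-tetrahydronaphthalen-1-ol
Product: 5 (R)-5-hydroxy-3,4,5,6,7,8-hexahydronaphthalen-1(2H)-one, via lithium alkoxide 3 (not isolated), via dienol ether 4 (not isolated)
Conditions: n-BuLi, THF, −78 °C; Li, NH3(l), t-BuOH, −78 to −33 °C; isoprene, NH4Cl; then 0.5 M HCl, THF, 0 to 20 °C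
Reagents that add atoms: water, O
Why: Birch reduction of the anisole ring, then enol ether hydrolysis and acid-mediated conjugation; the benzylic oxygen travels as its lithium alkoxide, which has no leaving group to lose and so should resist C–O hydrogenolysis. The methoxy group on C4 and the alkoxide-bearing substituent on C10 both keep their ipso and para carbons unreduced, so hydrogen should go to C5 and C2, and hydrolysis then gives the C4 ketone with a C1=C10 alkene that moves into conjugation as C5=C10. The C9 stereocentre is not touched.

Step 3
Reactants: 5 (R)-5-hydroxy-3,4,5,6,7,8-hexahydronaphthalen-1(2H)-one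
Product: 6 (R)-5-[(tert-butyldimethylsilyl)oxy]-3,4,5,6,7,8-hexahydronaphthalen-1(2H)-one
Conditions: TBSCl, imidazole, DMF, 20 °C
Reagents that add atoms: tert-butyldimethylsilyl chloride, CC(C)(C)[Si](C)(C)Cl
Why: Standard silylation of a secondary alcohol. The silyl ether shields the α face in step 5 and survives every reductive step up to step 10.

Step 4
Reactants: 6 (R)-5-[(tert-butyldimethylsilyl)oxy]-3,4,5,6,7,8-hexahydronaphthalen-1(2H)-one
Product: 7 (1S,5R)-5-[(tert-butyldimethylsilyl)oxy]-1,2,3,4,5,6,7,8-octahydronaphthalen-1-ol
Conditions: (R)-2-methyl-CBS-oxazaborolidine (15 mol%), BH3·SMe2, THF, −30 °C; MeOH, aq. NH4Cl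
Reagents that add atoms: none
Why: Corey–Bakshi–Shibata reduction of an α-substituted cyclic enone, with the tetrasubstituted alkene arm as the large group. The (R)-catalyst should deliver hydride to the α face and give the (S)-carbinol at C4 (β hydroxyl), trans to the C9 silyl ether; the new centre is under reagent control and the remote C9 centre has little influence.

Step 5
Reactants: 7 (1S,5R)-5-[(tert-butyldimethylsilyl)oxy]-1,2,3,4,5,6,7,8-octahydronaphthalen-1-ol
Product: 8 (1R,2S,6R,7R)-7-[(tert-butyldimethylsilyl)oxy]tricyclo[4.4.1.0^1,6]undecan-2-ol
Conditions: Et2Zn, CH2I2, CH2Cl2, 0 to 20 °C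
Reagents that add atoms: diiodomethane, ICI
Why: Hydroxyl-directed Simmons–Smith cyclopropanation in the Furukawa variant: Et2Zn deprotonates the C4 carbinol and exchanges with CH2I2 to give an iodomethylzinc carbenoid held by the zinc alkoxide. The CH2 unit is transferred to C5=C10 in one concerted butterfly-type [2+1] step, so C20–C10 and C20–C5 form together and the three-membered ring closes across the ring-fusion alkene without an open intermediate. The closest known reaction is the directed cyclopropanation of cyclohex-2-enols and of ring-fusion octalinols, which gives the syn cyclopropylcarbinol. Both new stereocentres, C5 and C10, are set by the C4 carbinol, because a carbenoid bound to the β oxygen can reach only the β face, so C20 ends up β on both carbons. The C9 silyl ether lies on the α face and adds a steric bias in the same direction, while being too hindered to bind zinc itself. The step needs face selectivity only, since 7 has a single alkene, and it needs carbenoid transfer to outrun O-methylation, which the electron-rich tetrasubstituted alkene and the proximity of the alkoxide should ensure. The C5–C20 bond made here is temporary and is cut again in step 7.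

Step 6
Reactants: 8 (1R,2S,6R,7R)-7-[(tert-butyldimethylsilyl)oxy]tricyclo[4.4.1.0^1,6]undecan-2-ol
Product: 9 (1R,6R,7R)-7-[(tert-butyldimethylsilyl)oxy]tricyclo[4.4.1.0^1,6]undecan-2-one
Conditions: (n-Pr)4N[RuO4] (5 mol%), N-methylmorpholine N-oxide, 4 Å sieves, CH2Cl2, 20 °C
Reagents that add atoms: none
Why: Ley–Griffith oxidation of a secondary cyclopropylcarbinol under neutral conditions, which spares the cyclopropane and the silyl ether. The directing carbinol is erased only after C5 and C10 are set.

Step 7
Reactants: 9 (1R,6R,7R)-7-[(tert-butyldimethylsilyl)oxy]tricyclo[4.4.1.0^1,6]undecan-2-one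
Product: 11 (4aS,5R)-5-[(tert-butyldimethylsilyl)oxy]-4a-methyl-2,3,4,4a,5,6,7,8-octahydronaphthalen-1-yl trifluoromethanesulfonate, via lithium enolate 10 (not isolated)
Conditions: Li, NH3(l), THF, t-BuOH (1 equiv), −78 °C; isoprene; NH3 evaporated; PhNTf2, THF, 0 to 20 °C
Reagents that add atoms: N-phenylbis(trifluoromethanesulfonimide), O=S(=O)(N(c1ccccc1)S(=O)(=O)C(F)(F)F)C(F)(F)F
Why: Dissolving-metal cleavage of a conjugated cyclopropyl ketone: the ketyl opens the cyclopropane bond that overlaps the carbonyl π system, C5–C20 (exocyclic to ring A), so C20 stays on C10 as the β methyl group and the C4–C5 enolate 10 forms with defined regiochemistry. O-Sulfonylation with PhNTf2, as in the reductive triflation of enones, fixes that regiochemistry as the enol triflate. C10 keeps the configuration set in step 5.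

Step 8
Reactants: 11 (4aS,5R)-5-[(tert-butyldimethylsilyl)oxy]-4a-methyl-2,3,4,4a,5,6,7,8-octahydronaphthalen-1-yl trifluoromethanesulfonate
Product: 12 methyl (4aS,5R)-5-[(tert-butyldimethylsilyl)oxy]-4a-methyl-2,3,4,4a,5,6,7,8-octahydronaphthalene-1-carboxylate
Conditions: Pd(OAc)2 (10 mol%), PPh3, CO (1 atm), MeOH, Et3N, DMF, 60 °C
Reagents that add atoms: carbon monoxide, [C-]#[O+]; methanol, CO
Why: Palladium-catalysed methoxycarbonylation of an enol triflate (oxidative addition to zerovalent palladium, CO insertion, methanolysis). It places C19 on C4 at the ester oxidation level.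

Step 9
Reactants: 12 methyl (4aS,5R)-5-[(tert-butyldimethylsilyl)oxy]-4a-methyl-2,3,4,4a,5,6,7,8-octahydronaphthalene-1-carboxylate
Product: 14 methyl (1S,4aS,5R,8aR)-5-[(tert-butyldimethylsilyl)oxy]-1,4a-dimethyldecahydronaphthalene-1-carboxylate, via lithium ester enolate 13 (not isolated)
Conditions: Li, NH3(l), THF, t-BuOH (1 equiv), −78 °C; isoprene; MeI, −78 to −33 °C
Reagents that add atoms: iodomethane, CI
Why: Reductive alkylation of an α,β-unsaturated ester: two-electron reduction and axial protonation at C5 on the α face, anti to the C10 methyl group, should give the trans ring fusion and ester enolate 13. Iodomethane then attacks C4 from the equatorial α face, away from the 1,3-diaxial C10 methyl group, which leaves the ester axial (β) as in the 19-oate series.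

Step 10
Reactants: 14 methyl (1S,4aS,5R,8aR)-5-[(tert-butyldimethylsilyl)oxy]-1,4a-dimethyldecahydronaphthalene-1-carboxylate
Product: 15 methyl (1S,4aS,5R,8aR)-5-hydroxy-1,4a-dimethyldecahydronaphthalene-1-carboxylate
Conditions: HF (48% aq.), MeCN, 20 to 40 °C
Reagents that add atoms: none
Why: Acidic fluoride cleavage of a hindered secondary silyl ether. The saturated, hindered ester has no other group that reacts.

Step 11
Reactants: 15 methyl (1S,4aS,5R,8aR)-5-hydroxy-1,4a-dimethyldecahydronaphthalene-1-carboxylate
Product: 16 methyl (1S,4aS,8aR)-1,4a-dimethyl-5-oxodecahydronaphthalene-1-carboxylate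
Conditions: (n-Pr)4N[RuO4] (5 mol%), N-methylmorpholine N-oxide, 4 Å sieves, CH2Cl2, 20 °C
Reagents that add atoms: none
Why: Ley–Griffith oxidation of the secondary alcohol to the C9 ketone. C10 is quaternary, so no stereocentre can epimerise.

Step 12
Reactants: 16 methyl (1S,4aS,8aR)-1,4a-dimethyl-5-oxodecahydronaphthalene-1-carboxylate
Product: 18 methyl (1S,4aS,8aR)-1,4a,6-trimethyl-5-oxodecahydronaphthalene-1-carboxylate (C6 epimers), via lithium enolate 17 (not isolated)
Conditions: LiN(i-Pr)2, THF, −78 °C; MeI, −78 to 0 °C
Reagents that add atoms: iodomethane, CI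
Why: Kinetic enolate alkylation; the ketone can enolise only toward C8 because C10 is quaternary, and the ester has no α hydrogen. The configuration at C8 does not matter because the centre becomes sp2 in step 13.

Step 13
Reactants: 18 methyl (1S,4aS,8aR)-1,4a,6-trimethyl-5-oxodecahydronaphthalene-1-carboxylate (C6 epimers)
Product: 20 methyl (1S,4aS,8aR)-1,4a,6-trimethyl-5-{[(trifluoromethyl)sulfonyl]oxy}-1,2,3,4,4a,7,8,8a-octahydronaphthalene-1-carboxylate, via potassium enolate 19 (not isolated)
Conditions: KN(SiMe3)2, THF, −78 to 0 °C; PhNTf2, 0 to 20 °C
Reagents that add atoms: N-phenylbis(trifluoromethanesulfonimide), O=S(=O)(N(c1ccccc1)S(=O)(=O)C(F)(F)F)C(F)(F)F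
Why: Enol triflate formation from the only possible, tetrasubstituted enolate, as is routine for 2,2,6-trialkylcyclohexanones. It fixes the alkene between C8 and C9.

Step 14
Reactants: 21 (E)-3-methylpent-2-en-4-yn-1-ol
Product: 22 (E)-tert-butyldimethyl[(3-methylpent-2-en-4-yn-1-yl)oxy]silane
Conditions: TBSCl, imidazole, CH2Cl2, 20 °C
Reagents that add atoms: tert-butyldimethylsilyl chloride, CC(C)(C)[Si](C)(C)Cl
Why: Standard silylation of a primary allylic alcohol. An allylic silyl ether, unlike the acetate, is inert to the palladium catalyst of step 16.

Step 15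
Reactants: 22 (E)-tert-butyldimethyl[(3-methylpent-2-en-4-yn-1-yl)oxy]silane
Product: 23 (E)-tert-butyldimethyl[(3-methylpenta-2,4-dien-1-yl)oxy]silane
Conditions: H2 (1 atm), Pd/CaCO3 poisoned with Pb(OAc)2 (Lindlar catalyst), quinoline, hexane, 20 °C
Reagents that add atoms: none
Why: Lindlar semihydrogenation of the terminal alkyne of a conjugated enyne, stopped after one equivalent of hydrogen. The trisubstituted (E)-alkene is not touched and keeps its geometry.

Step 16
Reactants: 23 (E)-tert-butyldimethyl[(3-methylpenta-2,4-dien-1-yl)oxy]silane; 20 methyl (1S,4aS,8aR)-1,4a,6-trimethyl-5-{[(trifluoromethyl)sulfonyl]oxy}-1,2,3,4,4a,7,8,8a-octahydronaphthalene-1-carboxylate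
Product: 25 methyl (1S,4aS,8aR)-5-[(3E)-5-[(tert-butyldimethylsilyl)oxy]-3-methylpent-3-en-1-yl]-1,4a,6-trimethyl-1,2,3,4,4a,7,8,8a-octahydronaphthalene-1-carboxylate, via alkylborane 24 (not isolated)
Conditions: 9-BBN, THF, 0 to 20 °C; then 20, Pd(dppf)Cl2 (10 mol%), K3PO4 (3 M aq.), DMF, 60 °C
Reagents that add atoms: none
Why: B-alkyl Suzuki–Miyaura coupling: 9-BBN adds boron to the terminal carbon of the monosubstituted alkene of the diene and leaves the trisubstituted alkene, and the primary alkylborane 24 couples with the enol triflate under Pd(dppf)Cl2. The C9–C11 bond forms with the ring alkene fixed by the triflate and the (E)-geometry carried in from 21; the hindered ester and the silyl ether tolerate the phosphate base.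

Step 17
Reactants: 25 methyl (1S,4aS,8aR)-5-[(3E)-5-[(tert-butyldimethylsilyl)oxy]-3-methylpent-3-en-1-yl]-1,4a,6-trimethyl-1,2,3,4,4a,7,8,8a-octahydronaphthalene-1-carboxylate
Product: 26 methyl (1S,4aS,8aR)-5-[(3E)-5-hydroxy-3-methylpent-3-en-1-yl]-1,4a,6-trimethyl-1,2,3,4,4a,7,8,8a-octahydronaphthalene-1-carboxylate
Conditions: n-Bu4NF, THF, 0 to 20 °C
Reagents that add atoms: none
Why: Fluoride cleavage of a primary allylic silyl ether. The axial ester is too hindered to be attacked, and no acid is present that could shift the alkenes.

Step 18
Reactants: 26 methyl (1S,4aS,8aR)-5-[(3E)-5-hydroxy-3-methylpent-3-en-1-yl]-1,4a,6-trimethyl-1,2,3,4,4a,7,8,8a-octahydronaphthalene-1-carboxylate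
Product: 27 methyl (1S,4aS,8aR)-5-[(3E)-5-acetoxy-3-methylpent-3-en-1-yl]-1,4a,6-trimethyl-1,2,3,4,4a,7,8,8a-octahydronaphthalene-1-carboxylate
Conditions: Ac2O, pyridine, DMAP (cat.), CH2Cl2, 20 °C
Reagents that add atoms: acetic anhydride, CC(=O)OC(C)=O
Why: Acylation of a primary allylic alcohol under nucleophilic catalysis. It is placed last so that the acetate meets no metal, base or reductant.

## Compound list

1 | 5-methoxy-3,4-dihydronaphthalen-1(2H)-one (5-methoxy-1-tetralone) | COc1cccc2C(=O)CCCc12 | starting material
2 | (R)-5-methoxy-1,2,3,4-tetrahydronaphthalen-1-ol | O[C@@H]1CCCc2c(OC)cccc12 | intermediate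
3 | lithium (R)-5-methoxy-1,2,3,4-tetrahydronaphthalen-1-olate | [Li+].[O-][C@@H]1CCCc2c(OC)cccc12 | intermediate (not isolated)
4 | (1R)-5-methoxy-1,2,3,4,4a,7-hexahydronaphthalen-1-ol (either C4a epimer) | O[C@@H]1CCCC2C(OC)=CCC=C12 | intermediate (not isolated)
5 | (R)-5-hydroxy-3,4,5,6,7,8-hexahydronaphthalen-1(2H)-one | O=C1CCCC2=C1CCC[C@H]2O | intermediate
6 | (R)-5-[(tert-butyldimethylsilyl)oxy]-3,4,5,6,7,8-hexahydronaphthalen-1(2H)-one | O=C1CCCC2=C1CCC[C@H]2O[Si](C)(C)C(C)(C)C | intermediate
7 | (1S,5R)-5-[(tert-butyldimethylsilyl)oxy]-1,2,3,4,5,6,7,8-octahydronaphthalen-1-ol (hydroxyl β on C4, silyloxy α on C9) | O[C@H]1CCCC2=C1CCC[C@H]2O[Si](C)(C)C(C)(C)C | intermediate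
8 | (1R,2S,6R,7R)-7-[(tert-butyldimethylsilyl)oxy]tricyclo[4.4.1.0^1,6]undecan-2-ol (methylene bridge syn to hydroxyl, anti to silyloxy) | O[C@H]1CCC[C@@]23C[C@@]12CCC[C@H]3O[Si](C)(C)C(C)(C)C | intermediate
9 | (1R,6R,7R)-7-[(tert-butyldimethylsilyl)oxy]tricyclo[4.4.1.0^1,6]undecan-2-one | O=C1CCC[C@@]23C[C@@]12CCC[C@H]3O[Si](C)(C)C(C)(C)C | intermediate
10 | lithium (4aS,5R)-5-[(tert-butyldimethylsilyl)oxy]-4a-methyl-2,3,4,4a,5,6,7,8-octahydronaphthalen-1-olate | [Li+].[O-]C1=C2CCC[C@@H](O[Si](C)(C)C(C)(C)C)[C@@]2(C)CCC1 | intermediate (not isolated)
11 | (4aS,5R)-5-[(tert-butyldimethylsilyl)oxy]-4a-methyl-2,3,4,4a,5,6,7,8-octahydronaphthalen-1-yl trifluoromethanesulfonate | O=S(=O)(OC1=C2CCC[C@@H](O[Si](C)(C)C(C)(C)C)[C@@]2(C)CCC1)C(F)(F)F | intermediate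
12 | methyl (4aS,5R)-5-[(tert-butyldimethylsilyl)oxy]-4a-methyl-2,3,4,4a,5,6,7,8-octahydronaphthalene-1-carboxylate | COC(=O)C1=C2CCC[C@@H](O[Si](C)(C)C(C)(C)C)[C@@]2(C)CCC1 | intermediate
13 | lithium enolate of methyl 5-[(tert-butyldimethylsilyl)oxy]-4a-methyldecahydronaphthalene-1-carboxylate (C4=C(OLi)OMe; 5α-H, 9α-silyloxy, 10β-methyl) | [Li+].COC([O-])=C1CCC[C@]2(C)[C@H](O[Si](C)(C)C(C)(C)C)CCC[C@@H]12 | intermediate (not isolated)
14 | methyl (1S,4aS,5R,8aR)-5-[(tert-butyldimethylsilyl)oxy]-1,4a-dimethyldecahydronaphthalene-1-carboxylate (4β-CO2Me, 4α-Me, 5α-H, 9α-silyloxy, 10β-Me) | COC(=O)[C@@]1(C)CCC[C@]2(C)[C@H](O[Si](C)(C)C(C)(C)C)CCC[C@@H]12 | intermediate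
15 | methyl (1S,4aS,5R,8aR)-5-hydroxy-1,4a-dimethyldecahydronaphthalene-1-carboxylate | COC(=O)[C@@]1(C)CCC[C@]2(C)[C@H](O)CCC[C@@H]12 | intermediate
16 | methyl (1S,4aS,8aR)-1,4a-dimethyl-5-oxodecahydronaphthalene-1-carboxylate | COC(=O)[C@@]1(C)CCC[C@]2(C)C(=O)CCC[C@@H]12 | intermediate
17 | lithium enolate of 16 (C9(OLi)=C8) | [Li+].COC(=O)[C@@]1(C)CCC[C@]2(C)C([O-])=CCC[C@@H]12 | intermediate (not isolated)
18 | methyl (1S,4aS,8aR)-1,4a,6-trimethyl-5-oxodecahydronaphthalene-1-carboxylate (C6 epimers; C6 of the name is C8) | COC(=O)[C@@]1(C)CCC[C@]2(C)C(=O)C(C)CC[C@@H]12 | intermediate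
19 | potassium enolate of 18 (C9(OK)=C8) | [K+].COC(=O)[C@@]1(C)CCC[C@]2(C)C([O-])=C(C)CC[C@@H]12 | intermediate (not isolated)
20 | methyl (1S,4aS,8aR)-1,4a,6-trimethyl-5-{[(trifluoromethyl)sulfonyl]oxy}-1,2,3,4,4a,7,8,8a-octahydronaphthalene-1-carboxylate | COC(=O)[C@@]1(C)CCC[C@]2(C)C(OS(=O)(=O)C(F)(F)F)=C(C)CC[C@@H]12 | intermediate
21 | (E)-3-methylpent-2-en-4-yn-1-ol | C#C/C(C)=C/CO | starting material
22 | (E)-tert-butyldimethyl[(3-methylpent-2-en-4-yn-1-yl)oxy]silane | C#C/C(C)=C/CO[Si](C)(C)C(C)(C)C | intermediate
23 | (E)-tert-butyldimethyl[(3-methylpenta-2,4-dien-1-yl)oxy]silane | C=C/C(C)=C/CO[Si](C)(C)C(C)(C)C | intermediate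
24 | 9-[(3E)-5-[(tert-butyldimethylsilyl)oxy]-3-methylpent-3-en-1-yl]-9-borabicyclo[3.3.1]nonane | CC(C)(C)[Si](C)(C)OC/C=C(\C)CCB1C2CCCC1CCC2 | intermediate (not isolated)
25 | methyl (1S,4aS,8aR)-5-[(3E)-5-[(tert-butyldimethylsilyl)oxy]-3-methylpent-3-en-1-yl]-1,4a,6-trimethyl-1,2,3,4,4a,7,8,8a-octahydronaphthalene-1-carboxylate | COC(=O)[C@@]1(C)CCC[C@]2(C)C(CC/C(C)=C/CO[Si](C)(C)C(C)(C)C)=C(C)CC[C@@H]12 | intermediate
26 | methyl (1S,4aS,8aR)-5-[(3E)-5-hydroxy-3-methylpent-3-en-1-yl]-1,4a,6-trimethyl-1,2,3,4,4a,7,8,8a-octahydronaphthalene-1-carboxylate (methyl 15-hydroxylabda-8,13E-dien-19-oate) | COC(=O)[C@@]1(C)CCC[C@]2(C)C(CC/C(C)=C/CO)=C(C)CC[C@@H]12 | intermediate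
27 | methyl (1S,4aS,8aR)-5-[(3E)-5-acetoxy-3-methylpent-3-en-1-yl]-1,4a,6-trimethyl-1,2,3,4,4a,7,8,8a-octahydronaphthalene-1-carboxylate (methyl 15-acetoxylabda-8,13E-dien-19-oate, CNP0206695.1) | COC(=O)[C@@]1(C)CCC[C@]2(C)C(CC/C(C)=C/COC(C)=O)=C(C)CC[C@@H]12 | target

## Step count and least certain steps

Total: 18 steps. Longest linear sequence: 16 steps (steps 1–13 and 16–18, from 1). Steps 14 and 15 prepare the chain.

**Step 5 (key step).**
- Risk: methylene transfer to a tetrasubstituted alkene that is allylically oxygenated on both sides may be slow. O-methylation of the zinc alkoxide by excess carbenoid, or Lewis-acid-assisted loss of an allylic oxygen, could then compete. Delivery to the wrong face is the lesser concern.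
- Fallback (sets out from 6, returns at 9): nucleophilic methylene transfer replaces the electrophilic carbenoid. Corey–Chaykovsky cyclopropanation of the enone with dimethylsulfoxonium methylide (Me3S(O)I, NaH, DMSO, 50 °C) should add the ylide to C10 anti to the C9 silyloxy group, and the enolate then closes on C5. The cyclopropane would form on the same face without the C4 carbinol, and steps 4 to 6 fall away. No compound outside the list is made (F0).

**Step 2.**
- Risk: hydrogenolysis of the benzylic C–O bond whenever the alkoxide is protonated by the alcohol that the arene reduction needs. Protonation of the radical anion at C3 and C10 instead of C5 and C2 would leave an alkene that cannot move into conjugation.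
- Fallback (sets out from 1, returns at 5): the oxygen passes through the reduction as an enolate, which has no C(sp3)–O bond to break. This masking is argued from mechanism and is the least precedented part of the proposal.
  - Ketone 1 is deprotonated with LiN(i-Pr)2 to lithium 5-methoxy-3,4-dihydronaphthalen-1-olate F1.
  - The anisole ring is reduced (Li, NH3, t-BuOH), and the crude product is stirred with dilute HCl. This hydrolyses the enol ether and should draw the alkene into conjugation with both carbonyl groups, giving the achiral enedione 3,4,7,8-tetrahydronaphthalene-1,5(2H,6H)-dione F2.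
  - One carbonyl of F2 is reduced with (S)-2-methyl-CBS-oxazaborolidine and one equivalent of borane to give 5. The remaining enone is less electrophilic than the enedione, so over-reduction should be limited.

**Step 7.**
- Risk: proton transfer to enolate 10 before O-sulfonylation, which would give the ketone and, through it, scrambling of the enolate toward C3. The triflimide may also be consumed by lithium tert-butoxide. Opening of the ring-fusion bond C5–C10 is less likely.
- Fallback (sets out from 9, returns at 11): trapping and triflation are separated through an isolable enol ether.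
  - After the same reduction the enolate is silylated (Me3SiCl, Et3N, THF, −78 °C), and (4aS,5R)-5-[(tert-butyldimethylsilyl)oxy]-4a-methyl-1-[(trimethylsilyl)oxy]-2,3,4,4a,5,6,7,8-octahydronaphthalene F3 is isolated and purified.
  - Salt-free enolate 10 is regenerated with MeLi (THF, 0 °C) and sulfonylated with N-(5-chloropyridin-2-yl)triflimide.

**Step 16.**
- Risk: slow transmetalation of a primary alkyl group onto palladium at a tetrasubstituted carbon flanked by a quaternary one. β-Hydride elimination and hydrolysis of the triflate could then take over.
- Fallback (sets out from 20 and 22, returns at 25): an sp2–sp2 coupling, which hindered cyclohexenyl triflates undergo readily, replaces the sp3–sp2 one.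
  - Hydrostannation of alkyne 22 (Bu3SnH, Pd(PPh3)2Cl2) gives tert-butyldimethyl{[(2E,4E)-3-methyl-5-(tributylstannyl)penta-2,4-dien-1-yl]oxy}silane F4.
  - Stille coupling with 20 (Pd(PPh3)4, LiCl, DMF, 70 °C) gives methyl (1S,4aS,8aR)-5-[(1E,3E)-5-[(tert-butyldimethylsilyl)oxy]-3-methylpenta-1,3-dien-1-yl]-1,4a,6-trimethyl-1,2,3,4,4a,7,8,8a-octahydronaphthalene-1-carboxylate F5.
  - Diimide (from TsNHNH2 and NaOAc) should saturate only the disubstituted C11=C12 alkene, because the tri- and tetrasubstituted alkenes react far more slowly, and so give 25.

## Further compounds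

F0 | step 5 | none | none
F1 | step 2 | lithium 5-methoxy-3,4-dihydronaphthalen-1-olate | [Li+].[O-]C1=CCCc2c(OC)cccc12
F2 | step 2 | 3,4,7,8-tetrahydronaphthalene-1,5(2H,6H)-dione | O=C1CCCC2=C1CCCC2=O
F3 | step 7 | (4aS,5R)-5-[(tert-butyldimethylsilyl)oxy]-4a-methyl-1-[(trimethylsilyl)oxy]-2,3,4,4a,5,6,7,8-octahydronaphthalene | C[Si](C)(C)OC1=C2CCC[C@@H](O[Si](C)(C)C(C)(C)C)[C@@]2(C)CCC1
F4 | step 16 | tert-butyldimethyl{[(2E,4E)-3-methyl-5-(tributylstannyl)penta-2,4-dien-1-yl]oxy}silane | CCCC[Sn](CCCC)(CCCC)/C=C/C(C)=C/CO[Si](C)(C)C(C)(C)C
F5 | step 16 | methyl (1S,4aS,8aR)-5-[(1E,3E)-5-[(tert-butyldimethylsilyl)oxy]-3-methylpenta-1,3-dien-1-yl]-1,4a,6-trimethyl-1,2,3,4,4a,7,8,8a-octahydronaphthalene-1-carboxylate | COC(=O)[C@@]1(C)CCC[C@]2(C)C(/C=C/C(C)=C/CO[Si](C)(C)C(C)(C)C)=C(C)CC[C@@H]12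
A1 | alternative 1 | dimethyl trans-fused 5,5-(ethylenedioxy)-4a-methyl-4a,5,6,7,8,8a-hexahydronaphthalene-1,1(2H)-dicarboxylate | COC(=O)C1(C(=O)OC)CC=C[C@]2(C)C3(OCCO3)CCC[C@@H]12
A2 | alternative 1 | dimethyl 2-{4-[2-[(2E)-penta-2,4-dien-2-yl]-1,3-dioxolan-2-yl]butylidene}propanedioate | C=C/C=C(\C)C1(OCCO1)CCCC=C(C(=O)OC)C(=O)OC
A3 | alternative 2 | cis-fused 5-{[(tert-butyldimethylsilyl)oxy]methyl}-2,8a-dimethyl-4a,5,8,8a-tetrahydronaphthalene-1,4-dione | O=C1C=C(C)C(=O)[C@@]2(C)CC=C[C@@H](CO[Si](C)(C)C(C)(C)C)[C@@H]12
A4 | alternative 2 | 2,6-dimethyl-1,4-benzoquinone | CC1=CC(=O)C=C(C)C1=O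
A5 | alternative 2 | (E)-tert-butyldimethyl(penta-2,4-dien-1-yloxy)silane | C=C/C=C/CO[Si](C)(C)C(C)(C)C
A6 | alternative 3 | 3-methyl-2-(3-oxobutyl)-3-[(5E)-7-[(tert-butyldimethylsilyl)oxy]-5-methylhepta-1,5-dien-2-yl]cyclohexanone, the two new arms trans | O=C1CCC[C@](C)(C(=C)CC/C(C)=C/CO[Si](C)(C)C(C)(C)C)[C@H]1CCC(C)=O
A7 | alternative 3 | 3-methylcyclohex-2-en-1-one | CC1=CC(=O)CCC1
A8 | alternative 3 | diisobutyl[(5E)-7-[(tert-butyldimethylsilyl)oxy]-5-methylhepta-1,5-dien-2-yl]aluminium | CC(C)C[Al](CC(C)C)C(=C)CC/C(C)=C/CO[Si](C)(C)C(C)(C)C
A9 | alternative 3 | but-3-en-2-one | CC(=O)C=C
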